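**Retrosynthetic overview**
1. Last C–C bond: a Claisen–Schmidt condensation builds the chalcone enone on a ring-A methyl ketone. The acetyl group is placed by ortho-lithiation of a ring A that is still symmetric about the C3 axis, so no regiochemical choice arises.
2. Key bond C4–C5: a sparteine-controlled α-oxygenated alkyllithium (the carbinol carbon C5 used as the nucleophile) is inserted into the C4–B bond of a primary boronic ester by 1,2-metallate shift. C–B oxidation then gives the 5S alcohol under reagent control.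
3. The boronic ester (C3 with ring A, the E-styryl group and CH2B) comes in one step from a ring-A styrene, B2pin2 and an E-alkenyl iodide by an enantioselective Cu/Pd borylative coupling.
4. Building blocks: 5-methoxyresorcinol (ring A), 4-hydroxybenzaldehyde (styryl arene and chalcone ring B), 3-(4-hydroxyphenyl)propan-1-ol (C5–C7 and its arene). MOM ethers are used throughout and removed in one final operation.
5. Ring order: no ring is constructed; all four benzene rings are bought.

Assumption: chain carbons are called C1–C7 as in the diarylheptanoid (C1 = alkene CH on the arene, C3 = carbon on ring A, C5 = carbinol carbon); the target is then 3R,5S. Both enantiomers of sparteine are taken as commercial.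

**Route**

Step 1
Reactants: 1 5-methoxyresorcinol; 2 chloromethyl methyl ether
Product: 3 1-methoxy-3,5-bis(methoxymethoxy)benzene
Conditions: NaH, DMF, 0 °C; MOMCl, 0 °C to rt
Reagents that add atoms: chloromethyl methyl ether (2), COCCl
Why: Williamson ether synthesis in which both phenoxides are alkylated by the reactive α-chloro ether, giving two MOM groups that later act as ortho-directing groups.

Step 2
Reactants: 3 1-methoxy-3,5-bis(methoxymethoxy)benzene; 4 vinyl bromide
Product: 7 2-ethenyl-5-methoxy-1,3-bis(methoxymethoxy)benzene, via aryllithium 5 (not isolated), via arylzinc chloride 6 (not isolated)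
Conditions: n-BuLi, THF, 0 °C; ZnCl2, 0 °C to rt; vinyl bromide, Pd(OAc)2 (2 mol%), SPhos (4 mol%), 50 °C
Reagents that add atoms: vinyl bromide (4), C=CBr
Why: Directed ortho-metalation removes the hydrogen flanked by the two chelating MOM ethers, and after transmetalation to zinc a Negishi coupling with a catalyst suited to di-ortho-substituted partners delivers the styrene.

Step 3
Reactants: 8 4-hydroxybenzaldehyde; 2 chloromethyl methyl ether
Product: 9 4-(methoxymethoxy)benzaldehyde
Conditions: MOMCl, K2CO3, acetone, rt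
Reagents that add atoms: chloromethyl methyl ether (2), COCCl
Why: Williamson O-alkylation of the phenoxide; the aldehyde is untouched.

Step 4
Reactants: 9 4-(methoxymethoxy)benzaldehyde; 10 iodoform
Product: 11 1-[(E)-2-iodoethenyl]-4-(methoxymethoxy)benzene
Conditions: CrCl2 (6 equiv), CHI3 (2 equiv), THF, 0 °C to rt
Reagents that add atoms: iodoform (10), IC(I)I
Why: Takai olefination, in which the geminal dichromium species from CHI3 and CrCl2 adds to the aryl aldehyde and eliminates to give the E-alkenyl iodide with high selectivity.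

Step 5
Reactants: 7 2-ethenyl-5-methoxy-1,3-bis(methoxymethoxy)benzene; 11 1-[(E)-2-iodoethenyl]-4-(methoxymethoxy)benzene; 12 bis(pinacolato)diboron
Product: 13 2-[(2R,3E)-2-[4-methoxy-2,6-bis(methoxymethoxy)phenyl]-4-[4-(methoxymethoxy)phenyl]but-3-en-1-yl]-4,4,5,5-tetramethyl-1,3,2-dioxaborolane
Conditions: B2pin2, CuCl (10 mol%), (R)-DTBM-SEGPHOS (11 mol%), Pd(OAc)2 (3 mol%), RuPhos (6 mol%), NaOt-Bu, THF, rt
Reagents that add atoms: bis(pinacolato)diboron (12), CC1(C)OB(OC1(C)C)B1OC(C)(C)C(C)(C)O1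
Why: Proposed new method: an enantioselective three-component alkenylboration in which the bisphosphine-bound Cu–Bpin species adds syn across the vinyl group of 7 (boron to the terminal carbon, copper to the benzylic carbon, face chosen by the chiral ligand), the benzylic copper transmetalates to the alkenylpalladium iodide formed from 11 and zerovalent palladium, and reductive elimination makes the C3–C2 bond with retention of the E geometry; the closest known reaction type is the Cu/Pd-cocatalysed enantioselective arylboration and allylboration of vinylarenes, extended here to an alkenyl iodide and a 2,6-dialkoxystyrene, and the hand of the ligand that gives 3R is not known in advance, so it is confirmed on the first run and the antipode used if needed.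

Step 6
Reactants: 14 3-(4-hydroxyphenyl)propan-1-ol; 2 chloromethyl methyl ether
Product: 15 3-[4-(methoxymethoxy)phenyl]propan-1-ol
Conditions: MOMCl, K2CO3, acetone, rt
Reagents that add atoms: chloromethyl methyl ether (2), COCCl
Why: Chemoselective Williamson alkylation, since K2CO3 deprotonates only the phenol and the primary alcohol stays free.

Step 7
Reactants: 15 3-[4-(methoxymethoxy)phenyl]propan-1-ol; 16 2,4,6-tri(propan-2-yl)benzoyl chloride
Product: 17 3-[4-(methoxymethoxy)phenyl]propyl 2,4,6-tri(propan-2-yl)benzoate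
Conditions: TIBCl, Et3N, DMAP (cat.), CH2Cl2, reflux
Reagents that add atoms: 2,4,6-tri(propan-2-yl)benzoyl chloride (16), CC(C)c1cc(C(C)C)c(C(Cl)=O)c(C(C)C)c1
Why: DMAP-catalysed acylation gives the hindered benzoate, whose shielded carbonyl resists s-BuLi and directs α-lithiation.

Step 8
Reactants: 17 3-[4-(methoxymethoxy)phenyl]propyl 2,4,6-tri(propan-2-yl)benzoate; 13 2-[(2R,3E)-2-[4-methoxy-2,6-bis(methoxymethoxy)phenyl]-4-[4-(methoxymethoxy)phenyl]but-3-en-1-yl]-4,4,5,5-tetramethyl-1,3,2-dioxaborolane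
Product: 21 (3S,5R,6E)-5-[4-methoxy-2,6-bis(methoxymethoxy)phenyl]-1,7-bis[4-(methoxymethoxy)phenyl]hept-6-en-3-ol, via lithiated benzoate 18 (not isolated), via boronate complex 19 (not isolated), via secondary boronic ester 20 (not isolated)
Conditions: s-BuLi, (+)-sparteine, Et2O, −78 °C, 5 h; add 13, −78 °C, 2 h; then 35 °C, 12 h; NaOH, H2O2, THF/H2O, 0 °C to rt
Reagents that add atoms: hydrogen peroxide, OO
Why: Hoppe–Aggarwal lithiation–borylation, in which s-BuLi/(+)-sparteine removes the pro-R hydrogen next to oxygen to give the configurationally stable (R)-α-oxyalkyllithium 18 (carbinol carbon C5 as nucleophile), this adds to boron of 13 with retention, the C4 group migrates from boron to C5 with inversion and loss of the benzoate (1,2-metallate rearrangement), and stereoretentive C–B oxidation gives the 5S alcohol under reagent control with C3 untouched and minor diastereomers removed by chromatography.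

Step 9
Reactants: 21 (3S,5R,6E)-5-[4-methoxy-2,6-bis(methoxymethoxy)phenyl]-1,7-bis[4-(methoxymethoxy)phenyl]hept-6-en-3-ol; 22 N-methoxy-N-methylacetamide
Product: 25 1-[3-[(1E,3R,5S)-5-hydroxy-1,7-bis[4-(methoxymethoxy)phenyl]hept-1-en-3-yl]-6-methoxy-2,4-bis(methoxymethoxy)phenyl]ethan-1-one, via dilithio species 23 (not isolated), via tetrahedral adduct 24 (not isolated)
Conditions: n-BuLi (1 equiv), THF, −78 °C; s-BuLi, TMEDA, −78 to −40 °C; MeC(O)N(OMe)Me, −78 to 0 °C; H2O
Reagents that add atoms: N-methoxy-N-methylacetamide (22), CC(=O)N(C)OC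
Why: Directed ortho-metalation in which, after the C5 hydroxyl is capped as its lithium alkoxide, the ring-A hydrogen flanked by OMOM and OMe is removed fastest at low temperature (the two such hydrogens are equivalent and the hindered C3–H is kinetically left alone), and the aryllithium is acylated by the Weinreb amide through a chelated tetrahedral adduct that releases the methyl ketone only on quench.

Step 10
Reactants: 25 1-[3-[(1E,3R,5S)-5-hydroxy-1,7-bis[4-(methoxymethoxy)phenyl]hept-1-en-3-yl]-6-methoxy-2,4-bis(methoxymethoxy)phenyl]ethan-1-one; 9 4-(methoxymethoxy)benzaldehyde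
Product: 27 (2E)-1-[3-[(1E,3R,5S)-5-hydroxy-1,7-bis[4-(methoxymethoxy)phenyl]hept-1-en-3-yl]-6-methoxy-2,4-bis(methoxymethoxy)phenyl]-3-[4-(methoxymethoxy)phenyl]prop-2-en-1-one, via aldol adduct 26 (not isolated)
Conditions: KOH, EtOH/H2O, rt
Reagents that add atoms: none
Why: Claisen–Schmidt aldol condensation, in which the acetophenone enolate adds to the non-enolisable aldehyde and E1cB dehydration gives the E-enone, while the capped 2′-oxygen prevents flavanone formation and hydroxide does not touch C3 or C5.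

Step 11
Reactants: 27 (2E)-1-[3-[(1E,3R,5S)-5-hydroxy-1,7-bis[4-(methoxymethoxy)phenyl]hept-1-en-3-yl]-6-methoxy-2,4-bis(methoxymethoxy)phenyl]-3-[4-(methoxymethoxy)phenyl]prop-2-en-1-one
Product: 29 calyxin A, via hexakis-trimethylsilyl ether 28 (not isolated)
Conditions: TMSOTf, 2,2′-bipyridyl, MeCN, 0 °C to rt; then H2O, rt
Reagents that add atoms: none
Why: Chemoselective cleavage of aromatic MOM ethers with TMSOTf/2,2′-bipyridyl, in which the silyl-activated acetal is captured by bipyridyl to leave aryl silyl ethers that hydrolyse on adding water, so no free strong acid meets the acid-labile 4-hydroxystyryl/C5-hydroxyl pair and C3 cannot epimerise.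

**Compound list**
1 | 5-methoxyresorcinol (3,5-dihydroxyanisole) | COc1cc(O)cc(O)c1 | starting material
2 | chloromethyl methyl ether | COCCl | starting material
3 | 1-methoxy-3,5-bis(methoxymethoxy)benzene | COCOc1cc(OC)cc(OCOC)c1 | intermediate
4 | vinyl bromide | C=CBr | starting material
5 | [4-methoxy-2,6-bis(methoxymethoxy)phenyl]lithium | COCOc1cc(OC)cc(OCOC)c1[Li] | intermediate
6 | chloro[4-methoxy-2,6-bis(methoxymethoxy)phenyl]zinc | COCOc1cc(OC)cc(OCOC)c1[Zn]Cl | intermediate
7 | 2-ethenyl-5-methoxy-1,3-bis(methoxymethoxy)benzene | COCOc1cc(OC)cc(OCOC)c1C=C | intermediate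
8 | 4-hydroxybenzaldehyde | O=Cc1ccc(O)cc1 | starting material
9 | 4-(methoxymethoxy)benzaldehyde | COCOc1ccc(C=O)cc1 | intermediate
10 | iodoform | IC(I)I | starting material
11 | 1-[(E)-2-iodoethenyl]-4-(methoxymethoxy)benzene | COCOc1ccc(/C=C/I)cc1 | intermediate
12 | bis(pinacolato)diboron | CC1(C)OB(OC1(C)C)B1OC(C)(C)C(C)(C)O1 | starting material
13 | 2-[(2R,3E)-2-[4-methoxy-2,6-bis(methoxymethoxy)phenyl]-4-[4-(methoxymethoxy)phenyl]but-3-en-1-yl]-4,4,5,5-tetramethyl-1,3,2-dioxaborolane | COc1cc(OCOC)c([C@@H](/C=C/c2ccc(OCOC)cc2)CB2OC(C)(C)C(C)(C)O2)c(OCOC)c1 | intermediate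
14 | 3-(4-hydroxyphenyl)propan-1-ol | OCCCc1ccc(O)cc1 | starting material
15 | 3-[4-(methoxymethoxy)phenyl]propan-1-ol | COCOc1ccc(CCCO)cc1 | intermediate
16 | 2,4,6-tri(propan-2-yl)benzoyl chloride | CC(C)c1cc(C(C)C)c(C(Cl)=O)c(C(C)C)c1 | starting material
17 | 3-[4-(methoxymethoxy)phenyl]propyl 2,4,6-tri(propan-2-yl)benzoate | COCOc1ccc(CCCOC(=O)c2c(C(C)C)cc(C(C)C)cc2C(C)C)cc1 | intermediate
18 | (1R)-1-lithio-3-[4-(methoxymethoxy)phenyl]propyl 2,4,6-tri(propan-2-yl)benzoate (sparteine complex) | [Li][C@@H](OC(=O)c1c(C(C)C)cc(C(C)C)cc1C(C)C)CCc1ccc(OCOC)cc1 | intermediate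
19 | lithium [(2R,3E)-2-[4-methoxy-2,6-bis(methoxymethoxy)phenyl]-4-[4-(methoxymethoxy)phenyl]but-3-en-1-yl]{(1R)-3-[4-(methoxymethoxy)phenyl]-1-[2,4,6-tri(propan-2-yl)benzoyloxy]propyl}(pinacolato)borate | COc1cc(OCOC)c([C@@H](/C=C/c2ccc(OCOC)cc2)C[B-]2(OC(C)(C)C(C)(C)O2)[C@@H](OC(=O)c2c(C(C)C)cc(C(C)C)cc2C(C)C)CCc2ccc(OCOC)cc2)c(OCOC)c1.[Li+] | intermediate
20 | 2-[(3S,5R,6E)-5-[4-methoxy-2,6-bis(methoxymethoxy)phenyl]-1,7-bis[4-(methoxymethoxy)phenyl]hept-6-en-3-yl]-4,4,5,5-tetramethyl-1,3,2-dioxaborolane | COc1cc(OCOC)c([C@@H](/C=C/c2ccc(OCOC)cc2)C[C@@H](B2OC(C)(C)C(C)(C)O2)CCc2ccc(OCOC)cc2)c(OCOC)c1 | intermediate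
21 | (3S,5R,6E)-5-[4-methoxy-2,6-bis(methoxymethoxy)phenyl]-1,7-bis[4-(methoxymethoxy)phenyl]hept-6-en-3-ol | COc1cc(OCOC)c([C@@H](/C=C/c2ccc(OCOC)cc2)C[C@@H](O)CCc2ccc(OCOC)cc2)c(OCOC)c1 | intermediate
22 | N-methoxy-N-methylacetamide | CC(=O)N(C)OC | starting material
23 | lithium (3S,5R,6E)-5-[3-lithio-4-methoxy-2,6-bis(methoxymethoxy)phenyl]-1,7-bis[4-(methoxymethoxy)phenyl]hept-6-en-3-olate | COc1cc(OCOC)c([C@@H](/C=C/c2ccc(OCOC)cc2)C[C@@H](O[Li])CCc2ccc(OCOC)cc2)c(OCOC)c1[Li] | intermediate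
24 | dilithium salt of the N-methoxy-N-methyl hemiaminal adduct of 23 with 22 | COc1cc(OCOC)c([C@@H](/C=C/c2ccc(OCOC)cc2)C[C@@H](O[Li])CCc2ccc(OCOC)cc2)c(OCOC)c1C(C)(O[Li])N(C)OC | intermediate
25 | 1-[3-[(1E,3R,5S)-5-hydroxy-1,7-bis[4-(methoxymethoxy)phenyl]hept-1-en-3-yl]-6-methoxy-2,4-bis(methoxymethoxy)phenyl]ethan-1-one | COc1cc(OCOC)c([C@@H](/C=C/c2ccc(OCOC)cc2)C[C@@H](O)CCc2ccc(OCOC)cc2)c(OCOC)c1C(C)=O | intermediate
26 | 3-hydroxy-1-[3-[(1E,3R,5S)-5-hydroxy-1,7-bis[4-(methoxymethoxy)phenyl]hept-1-en-3-yl]-6-methoxy-2,4-bis(methoxymethoxy)phenyl]-3-[4-(methoxymethoxy)phenyl]propan-1-one (new carbinol centre undefined) | COc1cc(OCOC)c([C@@H](/C=C/c2ccc(OCOC)cc2)C[C@@H](O)CCc2ccc(OCOC)cc2)c(OCOC)c1C(=O)CC(O)c1ccc(OCOC)cc1 | intermediate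
27 | (2E)-1-[3-[(1E,3R,5S)-5-hydroxy-1,7-bis[4-(methoxymethoxy)phenyl]hept-1-en-3-yl]-6-methoxy-2,4-bis(methoxymethoxy)phenyl]-3-[4-(methoxymethoxy)phenyl]prop-2-en-1-one | COc1cc(OCOC)c([C@@H](/C=C/c2ccc(OCOC)cc2)C[C@@H](O)CCc2ccc(OCOC)cc2)c(OCOC)c1C(=O)/C=C/c1ccc(OCOC)cc1 | intermediate
28 | hexakis(trimethylsilyl) ether of calyxin A (five aryl and one alkyl silyl ether) | COc1cc(O[Si](C)(C)C)c([C@@H](/C=C/c2ccc(O[Si](C)(C)C)cc2)C[C@@H](O[Si](C)(C)C)CCc2ccc(O[Si](C)(C)C)cc2)c(O[Si](C)(C)C)c1C(=O)/C=C/c1ccc(O[Si](C)(C)C)cc1 | intermediate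
29 | calyxin A, (2E)-1-[2,4-dihydroxy-3-[(1E,3R,5S)-5-hydroxy-1,7-bis(4-hydroxyphenyl)hept-1-en-3-yl]-6-methoxyphenyl]-3-(4-hydroxyphenyl)prop-2-en-1-one | COc1cc(O)c([C@@H](/C=C/c2ccc(O)cc2)C[C@@H](O)CCc2ccc(O)cc2)c(O)c1C(=O)/C=C/c1ccc(O)cc1 | target

**Step count and risks**

Total: 11 steps. Longest linear sequence: 7 steps (1, 2, 5, 8, 9, 10, 11).

Step 5 is the most likely to fail. The borylative coupling has no direct precedent with an alkenyl iodide and a twisted 2,6-dialkoxystyrene; borylcupration may be slow, 11 may be borylated directly, and the enantioselectivity is unknown. The fallback sets out from 3 and comes back at 13. Compound 3 is lithiated as in step 2 (aryllithium 5) and quenched with DMF to give 4-methoxy-2,6-bis(methoxymethoxy)benzaldehyde F1. A Horner–Wadsworth–Emmons reaction with triethyl phosphonoacetate and NaH gives ethyl (2E)-3-[4-methoxy-2,6-bis(methoxymethoxy)phenyl]prop-2-enoate F2, and i-Bu2AlH reduces it to (2E)-3-[4-methoxy-2,6-bis(methoxymethoxy)phenyl]prop-2-en-1-ol F3. ClP(O)(OEt)2 with DMAP and Et3N gives diethyl (2E)-3-[4-methoxy-2,6-bis(methoxymethoxy)phenyl]prop-2-en-1-yl phosphate F4, which is used cold and without storage. CuCl with a chiral sulfonate-bearing imidazolinium salt (N-heterocyclic carbene precursor) and NaOMe then transfers a CH2Bpin unit from bis(pinacolatoboryl)methane to the aryl-bearing alkene carbon in an enantioselective SN2′ allylic substitution, giving 2-[(2R)-2-[4-methoxy-2,6-bis(methoxymethoxy)phenyl]but-3-en-1-yl]-4,4,5,5-tetramethyl-1,3,2-dioxaborolane F5. Separately, 9 is methylenated with Ph3P=CH2 to 1-ethenyl-4-(methoxymethoxy)benzene F6. Cross-metathesis of F5 with F6 (second-generation Grubbs catalyst) installs the E-aryl alkene and gives 13.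

Step 9 is the second risk. A strong base meets the allylic C3–H and three other MOM-bearing rings, so epimerisation at C3 or lithiation at the wrong ring is possible. The fallback sets out from 21 and comes back at 25, and replaces deprotonation by electrophilic aromatic substitution with an electrophile that prefers the trialkoxy ring over the alkene. Compound 21 is silylated (TBSOTf, 2,6-lutidine) to tert-butyl-[(3S,5R,6E)-5-[4-methoxy-2,6-bis(methoxymethoxy)phenyl]-1,7-bis[4-(methoxymethoxy)phenyl]hept-6-en-3-yl]oxy-dimethylsilane F7. Vilsmeier–Haack-type acetylation with N,N-dimethylacetamide and POCl3 (CH2Cl2, 0 °C to rt) attacks only ring A and gives the ring-A N,N-dimethyl ketiminium dichlorophosphate F8. Aqueous NaOAc hydrolyses it to the C5-silylated acetophenone F9, and TBAF removes the silyl group to give 25.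

Step 11 is the third risk. Five MOM groups must leave a molecule that holds an enone, a latent flavanone (2′-hydroxychalcone) and an acid-labile hydroxystyrene next to a free alcohol. The fallback sets out from 25 and comes back at 29, and takes the protecting groups off before the enone exists. Compound 25 is treated with TMSOTf and 2,2′-bipyridyl to give the pentakis(trimethylsilyl) ether of the deprotected acetophenone F10, which water converts into 1-[2,4-dihydroxy-3-[(1E,3R,5S)-5-hydroxy-1,7-bis(4-hydroxyphenyl)hept-1-en-3-yl]-6-methoxyphenyl]ethan-1-one F11. A protecting-group-free Claisen–Schmidt condensation of F11 with 8 (excess KOH, EtOH/H2O, both partners as phenolates) then gives 29 with no acid treatment after the enone is formed.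

**Further compounds**
F1 | step 5 | 4-methoxy-2,6-bis(methoxymethoxy)benzaldehyde | COCOc1cc(OC)cc(OCOC)c1C=O
F2 | step 5 | ethyl (2E)-3-[4-methoxy-2,6-bis(methoxymethoxy)phenyl]prop-2-enoate | CCOC(=O)/C=C/c1c(OCOC)cc(OC)cc1OCOC
F3 | step 5 | (2E)-3-[4-methoxy-2,6-bis(methoxymethoxy)phenyl]prop-2-en-1-ol | OC/C=C/c1c(OCOC)cc(OC)cc1OCOC
F4 | step 5 | diethyl (2E)-3-[4-methoxy-2,6-bis(methoxymethoxy)phenyl]prop-2-en-1-yl phosphate | CCOP(=O)(OCC)OC/C=C/c1c(OCOC)cc(OC)cc1OCOC
F5 | step 5 | 2-[(2R)-2-[4-methoxy-2,6-bis(methoxymethoxy)phenyl]but-3-en-1-yl]-4,4,5,5-tetramethyl-1,3,2-dioxaborolane | COc1cc(OCOC)c([C@@H](C=C)CB2OC(C)(C)C(C)(C)O2)c(OCOC)c1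
F6 | step 5 | 1-ethenyl-4-(methoxymethoxy)benzene | C=Cc1ccc(OCOC)cc1
F7 | step 9 | tert-butyl-[(3S,5R,6E)-5-[4-methoxy-2,6-bis(methoxymethoxy)phenyl]-1,7-bis[4-(methoxymethoxy)phenyl]hept-6-en-3-yl]oxy-dimethylsilane | COc1cc(OCOC)c([C@@H](/C=C/c2ccc(OCOC)cc2)C[C@@H](O[Si](C)(C)C(C)(C)C)CCc2ccc(OCOC)cc2)c(OCOC)c1
F8 | step 9 | ring-A N,N-dimethyl ketiminium dichlorophosphate of F7 | COc1cc(OCOC)c([C@@H](/C=C/c2ccc(OCOC)cc2)C[C@@H](O[Si](C)(C)C(C)(C)C)CCc2ccc(OCOC)cc2)c(OCOC)c1C(C)=[N+](C)C.[O-]P(=O)(Cl)Cl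
F9 | step 9 | 1-[3-[(1E,3R,5S)-5-[tert-butyl(dimethyl)silyl]oxy-1,7-bis[4-(methoxymethoxy)phenyl]hept-1-en-3-yl]-6-methoxy-2,4-bis(methoxymethoxy)phenyl]ethan-1-one | COc1cc(OCOC)c([C@@H](/C=C/c2ccc(OCOC)cc2)C[C@@H](O[Si](C)(C)C(C)(C)C)CCc2ccc(OCOC)cc2)c(OCOC)c1C(C)=O
F10 | step 11 | pentakis(trimethylsilyl) ether of F11 | COc1cc(O[Si](C)(C)C)c([C@@H](/C=C/c2ccc(O[Si](C)(C)C)cc2)C[C@@H](O[Si](C)(C)C)CCc2ccc(O[Si](C)(C)C)cc2)c(O[Si](C)(C)C)c1C(C)=O
F11 | step 11 | 1-[2,4-dihydroxy-3-[(1E,3R,5S)-5-hydroxy-1,7-bis(4-hydroxyphenyl)hept-1-en-3-yl]-6-methoxyphenyl]ethan-1-one | COc1cc(O)c([C@@H](/C=C/c2ccc(O)cc2)C[C@@H](O)CCc2ccc(O)cc2)c(O)c1C(C)=O
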